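## Structural features

The target is a flavone: benzene ring A is fused through C4a–C8a to the 4-pyranone ring C, and ring C carries the aryl ring B on C2 through the C2–C1' single bond. There is no stereocentre; the only conformational element is the twist about C2–C1' imposed by the 3-methoxy and 2'-hydroxy groups. Ring A is oxygenated on four of its six carbons (O1 on C8a, methoxy on C8 and C7, hydroxyl on C5) and only C6 bears hydrogen; ring C has a methoxy group on C3 next to the C4 carbonyl; ring B is a 2',3'-catechol. The fragile parts are the catechol (easily oxidised to an ortho-quinone, above all in base), the pyranone C2 (accepts hard nucleophiles with ring opening) and the chelated 5-OH, which must end free while three other oxygens are methylated. The real difficulty is regiochemical: C4a has two ortho oxygens, and the one that becomes O1 decides between the 5,7,8 pattern of the target and the isomeric 5,6,7 pattern, which classical closures of 2,6-dioxygenated aryl ketones tend to give as mixtures. A second difficulty is the oxygen on C3, which a plain flavone closure does not supply. The key step treats C2 and C3 as the two sp carbons of an aryl alkynyl ketone: the methoxy oxygen on the future C8a lies within reach of C2, so an iodonium ion on the triple bond closes ring C through O1–C2 and leaves an exchangeable iodine on C3.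

## Logic of the disconnections

**14 to 13.** The two benzyl–oxygen bonds on O2' and O3' are the last to be broken. The catechol is the most sensitive group, so it stays masked until a neutral final step. The forward step must leave the C2=C3 bond and the methyl ethers alone; the tetrasubstituted enol-ether double bond of 13 should meet this.

**13 to 11.** The C3–OMe bond is exchanged for C3–I, and the O5–H bond for an O5–S bond. This links the product of the ring closure to the target pattern in one operation, because one reagent can do the C–O coupling at C3 and cleave the sulfonate at O5. The forward step must couple faster than iodine is lost reductively and faster than methoxide attacks C2.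

**11 to 9.** The O1–C2 bond and the C3–I bond are cut, and the C8a oxygen regains its methyl group. Ring C opens to an acyclic alkynone and ring A becomes a derivative of a symmetrical phenol. The forward step must choose one of three ortho oxygens and must iodinate the alkyne and not the arenes. The design of 9 answers both needs:
- The sulfonate makes the O5 oxygen non-nucleophilic, lowers the electron density of ring A, and is cleaved in the next step at no extra cost.
- The benzyl ethers on ring B are inert to ICl at low temperature and to methoxide. Sulfonates or silyl ethers there would be cleaved in the methoxide step and would expose a catecholate to copper and to the methylating by-product.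

**9 to 3 and 6 (through 8 and 7).** The bond between the carbonyl carbon (C4) and the alkyne carbon (C3) is cut after lowering the ketone to a carbinol. This divides the molecule into a ring A aldehyde and a ring B alkyne of similar size. The acetylide must add to a di-ortho-substituted aldehyde without touching the sulfonate. The carbinol stereocentre of 8 is of no consequence, because it is oxidised away.

**6 to 4 (through 5).** The terminal alkyne carbon (the future C3) is removed from the aldehyde carbon (the future C2), and the two benzyl ethers are cut. This reaches a commercial catechol aldehyde. The homologation must be mild enough for the benzyl ethers.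

**3 to 1 (through 2).** The O–S bond and the aryl–CHO bond (C4a–C4) are cut. Because 1 is symmetrical, its two ortho positions are equivalent and only one monoaldehyde is possible; the whole ring A pattern then follows from one formylation. The forward step must stop at monoformylation.

## Other disconnections considered

**Alternative 1:** The cut goes through ring B at C1'–C2' and C3'–C4'; four ring B carbons come from a 2-pyranone and C2' and C3' from a two-carbon dienophile.
- Forward step: 3-[5-(benzyloxy)-3,7,8-trimethoxy-4-oxo-4H-chromen-2-yl]-2H-pyran-2-one A2 would add tris(trimethylsilyloxy)ethene A3 across pyranone C3 and C6 in a [4+2] cycloaddition. The bridged lactone would lose CO2 by retro-[4+2] reaction and Me3SiOH by 1,2-elimination, giving 5-(benzyloxy)-3,7,8-trimethoxy-2',3'-bis(trimethylsilyloxy)flavone A1. Desilylation and hydrogenolysis of the 5-benzyl ether would lead to 14.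
- In favour: both ring B oxygens arrive together, and the orientation of A3 does not matter, since both of its carbons carry a silyloxy group. The electron-poor pyranone and the electron-rich alkene are a matched pair. Ring B needs no benzyl groups, so no 2'-oxygen can interfere with a ring closure; on this point the alternative is better than the chosen plan.
- Against: the ring A regiochemistry, the closure of ring C and the C3 oxygen are all still unsolved on the way to A2. A2 also carries a base-labile lactone that would have to survive a chromone synthesis. The cycloaddition must form a bond at a pyranone carbon that bears the bulky chromone, and A3 is very sensitive to hydrolysis.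
- Comparison: the end game is of equal length (one hydrogenolysis after the silyl groups are lost). On structure the alternative addresses the easiest ring. On mechanism it is sound but hindered. On step economy it should be several steps longer, because A2 needs both a regiocontrolled chromone and a pyranone attachment.

**Alternative 2:** The cut is the C3–C4 bond.
- Forward step: in 6-(benzyloxy)-2-{1-[2,3-bis(benzyloxy)phenyl]-2-oxoethoxy}-3,4-dimethoxybenzaldehyde A5 (racemic), SmI2 would reduce the aromatic aldehyde to a ketyl that adds to the aliphatic aldehyde. This would give rac-(2R,3S,4S)-5,2',3'-tris(benzyloxy)-7,8-dimethoxyflavan-3,4-diol A4. The 3,4-cis relation would come from chelation of both oxygens by trivalent samarium, and the 2,3-trans relation from the pseudo-equatorial aryl group. Double oxidation to the 3,4-dione, which is the keto tautomer of 5,2',3'-tris(benzyloxy)-3-hydroxy-7,8-dimethoxyflavone A6, then 3-O-methylation and hydrogenolysis, would give 14.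
- In favour: the C3 oxygen is built in with the bond formation, so no halogen has to be exchanged for oxygen; here the alternative is better than the chosen plan. O1 is fixed by alkylation of a single free phenol, which is as secure as the sulfonate blocking of the chosen plan (equal). The conditions are neutral.
- Against: three stereocentres are made only to be destroyed. The sequence is a two-electron reduction followed by a four-electron oxidation, and diol cleavage competes in that oxidation. A5 is an enolisable alpha-aryloxy aldehyde that must be made beside an aryl aldehyde and through alkylation of a hindered phenol. Three steps follow the key step, against two in the chosen plan.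
- Comparison: better on the C3 oxygen, equal on regiocontrol, worse on redox economy, on stability of the precursor and on length.

**Alternative 3:** The cut is the O1–C8a bond, with ring A at the quinone oxidation level.
- Forward step: oxidation of 1-[2,3-bis(benzyloxy)phenyl]-3-(2,5-dihydroxy-4-methoxyphenyl)-2-methoxypropane-1,3-dione A9 would give 1-[2,3-bis(benzyloxy)phenyl]-2-methoxy-3-(4-methoxy-3,6-dioxocyclohexa-1,4-dien-1-yl)propane-1,3-dione A8. Its enol oxygen would add to the unsubstituted quinone carbon next to the acyl group (6-endo-trig oxa-Michael addition), and tautomerisation would give 2',3'-bis(benzyloxy)-5,8-dihydroxy-3,7-dimethoxyflavone A7. Selective methylation of the non-chelated 8-OH would give 13.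
- In favour: the 3-methoxy group is present from the start (better than the chosen plan). The closure site is fixed by the quinone itself, so O5 needs no protecting group (better). The route meets the chosen one at 13, with the same two steps after the key step (equal).
- Against: A8 is a doubly activated quinone with an enolisable dicarbonyl chain and is open to intermolecular Michael addition and redox side reactions. A9 has a free hydroxyl ortho to the ketone, which under acid would close in the conventional sense to a 6-hydroxy-7-methoxyflavone without the C5 oxygen. The oxidant must spare the bis(benzyloxy)phenyl ring. A7 is an air-sensitive 5,8-hydroquinone. The ring A building block is less accessible than 1.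
- Comparison: on structure it is attractive and in two respects superior. On mechanism it is less well precedented and relies on unstable intermediates. On step economy it is about equal only if A9 were easily made.

Key step: step 7

Remark on the chemistry: the atom mapping was checked and no structure needed correction. In 9 the methoxy group between the ketone and a second methoxy group becomes O1, so the sulfonate oxygen ends on C5 and the other two methoxy groups on C7 and C8. Compound 8 is racemic; its stereocentre is removed in step 6.

## Route

Step 1
Reactants: 1 3,4,5-trimethoxyphenol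
Product: 2 6-hydroxy-2,3,4-trimethoxybenzaldehyde
Conditions: MgCl2, Et3N, (CH2O)n, MeCN, reflux; then 1 M HCl
Reagents that add atoms: paraformaldehyde (reacts as formaldehyde), C=O
Why: Magnesium-mediated ortho-formylation of a phenol (Casnati–Skattebøl reaction): the magnesium phenoxide delivers formaldehyde to the ortho carbon through a chelate, and a second formaldehyde oxidises the salicyl alkoxide by hydride transfer. The two ortho positions of 1 are equivalent, so only one monoaldehyde can form.

Step 2
Reactants: 2 6-hydroxy-2,3,4-trimethoxybenzaldehyde
Product: 3 2-formyl-3,4,5-trimethoxyphenyl 4-methylbenzenesulfonate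
Conditions: TsCl, Et3N, DMAP (cat.), CH2Cl2, 0 °C to rt
Reagents that add atoms: 4-methylbenzenesulfonyl chloride, Cc1ccc(cc1)S(=O)(=O)Cl
Why: DMAP-catalysed O-sulfonylation of a phenol. The hydrogen bond to the aldehyde slows the reaction but should not prevent it, and the aldehyde and methyl ethers are inert.

Step 3
Reactants: 4 2,3-dihydroxybenzaldehyde
Product: 5 2,3-bis(benzyloxy)benzaldehyde
Conditions: BnBr, K2CO3, DMF, 60 °C
Reagents that add atoms: benzyl bromide, BrCc1ccccc1
Why: Williamson ether synthesis. Both phenoxides are alkylated and the aldehyde is untouched by carbonate.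

Step 4
Reactants: 5 2,3-bis(benzyloxy)benzaldehyde
Product: 6 1,2-bis(benzyloxy)-3-ethynylbenzene
Conditions: dimethyl (1-diazo-2-oxopropyl)phosphonate, K2CO3, MeOH, rt
Reagents that add atoms: dimethyl (1-diazo-2-oxopropyl)phosphonate, CC(=O)C(=[N+]=[N-])P(=O)(OC)OC
Why: Seyferth–Gilbert homologation in the Ohira–Bestmann version. Methanolysis of the acetyl group frees the diazomethylphosphonate anion, which olefinates the aldehyde; loss of N2 and a 1,2-hydrogen shift in the alkylidene carbene give the terminal alkyne. The mild carbonate conditions spare the benzyl ethers.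

Step 5
Reactants: 6 1,2-bis(benzyloxy)-3-ethynylbenzene; 3 2-formyl-3,4,5-trimethoxyphenyl 4-methylbenzenesulfonate
Product: 8 2-{3-[2,3-bis(benzyloxy)phenyl]-1-hydroxyprop-2-yn-1-yl}-3,4,5-trimethoxyphenyl 4-methylbenzenesulfonate (racemic), via lithium acetylide 7 (not isolated)
Conditions: 6, n-BuLi, THF, −78 °C; then 3, −78 °C; then AcOH, −78 °C
Reagents that add atoms: none
Why: 1,2-Addition of a lithium acetylide to an aldehyde. At −78 °C the aldehyde is far more electrophilic than the sulfonyl sulfur, and the cold acetic acid quench protonates the alkoxide before it can take over the tosyl group. The carbinol stereocentre forms without control (racemate) and is removed in step 6.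

Step 6
Reactants: 8 2-{3-[2,3-bis(benzyloxy)phenyl]-1-hydroxyprop-2-yn-1-yl}-3,4,5-trimethoxyphenyl 4-methylbenzenesulfonate (racemic)
Product: 9 2-{3-[2,3-bis(benzyloxy)phenyl]prop-2-ynoyl}-3,4,5-trimethoxyphenyl 4-methylbenzenesulfonate
Conditions: Dess–Martin periodinane, CH2Cl2, 0 °C to rt
Reagents that add atoms: none
Why: Dess–Martin oxidation of a secondary benzylic propargylic alcohol to the conjugated ynone. The neutral conditions leave the sulfonate, the ethers and the triple bond alone.

Step 7
Reactants: 9 2-{3-[2,3-bis(benzyloxy)phenyl]prop-2-ynoyl}-3,4,5-trimethoxyphenyl 4-methylbenzenesulfonate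
Product: 11 2',3'-bis(benzyloxy)-3-iodo-7,8-dimethoxy-5-(tosyloxy)flavone, via methyloxonium chloride 10 (not isolated)
Conditions: ICl (1.5 equiv), CH2Cl2, −78 °C, dark; then aq. Na2S2O3
Reagents that add atoms: iodine monochloride, ClI
Why: ICl forms an iodonium ion on the triple bond, and the ketone polarises it so that positive charge builds on the alkyne carbon bonded to ring B, the future C2, where the electron-rich ring B also stabilises it. The methoxy oxygen ortho to the ketone attacks this carbon anti to iodine, forming O1–C2 and closing ring C in the 6-endo-dig mode, while iodine becomes bonded to C3. Chloride then dealkylates the methyloxonium ion 10 by SN2 attack at the methyl group, releasing chloromethane and the neutral 4-pyranone. The closest known reaction type is the ICl-induced demethylative cyclisation of 2-methoxyaryl alkynyl ketones to 3-iodochromones and 3-iodoflavones. No stereocentre is created. The step needs a choice among three ortho oxygens: the sulfonate oxygen is too electron-poor to attack, so the 5,6,7 isomer cannot arise, and the 2'-benzyloxy oxygen could only close a five-membered ring (5-endo-dig) onto the carbon alpha to the ketone, where positive charge is disfavoured. The step also needs the alkyne to be iodinated in preference to the arenes: the acyl and sulfonyl groups lower the nucleophilicity of ring A at C6, the ynone lowers that of ring B, and low temperature with a small excess of ICl should keep arene iodination slow.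

Step 8
Reactants: 11 2',3'-bis(benzyloxy)-3-iodo-7,8-dimethoxy-5-(tosyloxy)flavone
Product: 13 2',3'-bis(benzyloxy)-5-hydroxy-3,7,8-trimethoxyflavone, via sodium 5-phenolate 12 (not isolated)
Conditions: CuI (cat.), 1,10-phenanthroline (cat.), NaOMe (excess), MeOH–DMF, 100 °C; then 1 M HCl
Reagents that add atoms: sodium methoxide, [Na+].[O-]C
Why: Ullmann-type copper-catalysed C–O coupling of the C3 iodide with methoxide installs the 3-methoxy group. The same methoxide cleaves the aryl sulfonate by attack at sulfur, and excess methoxide consumes the methyl tosylate formed. The phenanthroline ligand should let the coupling run below the temperature at which methoxide degrades the pyranone, and acidification returns the chelated 5-OH.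

Step 9
Reactants: 13 2',3'-bis(benzyloxy)-5-hydroxy-3,7,8-trimethoxyflavone
Product: 14 5,2',3'-trihydroxy-3,7,8-trimethoxyflavone
Conditions: H2 (1 atm), Pd/C, EtOAc–MeOH, rt
Reagents that add atoms: none
Why: Heterogeneous hydrogenolysis of aryl benzyl ethers. The tetrasubstituted C2=C3 enol-ether bond and the aryl methyl ethers should be inert to H2 over Pd/C at room temperature, and the neutral medium protects the freed catechol.

## Compound list

1 | 3,4,5-trimethoxyphenol | COc1cc(O)cc(OC)c1OC | starting material
2 | 6-hydroxy-2,3,4-trimethoxybenzaldehyde | COc1cc(O)c(C=O)c(OC)c1OC | intermediate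
3 | 2-formyl-3,4,5-trimethoxyphenyl 4-methylbenzenesulfonate | COc1cc(OS(=O)(=O)c2ccc(C)cc2)c(C=O)c(OC)c1OC | intermediate
4 | 2,3-dihydroxybenzaldehyde | O=Cc1cccc(O)c1O | starting material
5 | 2,3-bis(benzyloxy)benzaldehyde | O=Cc1cccc(OCc2ccccc2)c1OCc1ccccc1 | intermediate
6 | 1,2-bis(benzyloxy)-3-ethynylbenzene | C#Cc1cccc(OCc2ccccc2)c1OCc1ccccc1 | intermediate
7 | lithium [2,3-bis(benzyloxy)phenyl]ethynide | [Li+].[C-]#Cc1cccc(OCc2ccccc2)c1OCc1ccccc1 | intermediate
8 | 2-{3-[2,3-bis(benzyloxy)phenyl]-1-hydroxyprop-2-yn-1-yl}-3,4,5-trimethoxyphenyl 4-methylbenzenesulfonate (racemic) | COc1cc(OS(=O)(=O)c2ccc(C)cc2)c(C(O)C#Cc2cccc(OCc3ccccc3)c2OCc2ccccc2)c(OC)c1OC | intermediate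
9 | 2-{3-[2,3-bis(benzyloxy)phenyl]prop-2-ynoyl}-3,4,5-trimethoxyphenyl 4-methylbenzenesulfonate | COc1cc(OS(=O)(=O)c2ccc(C)cc2)c(C(=O)C#Cc2cccc(OCc3ccccc3)c2OCc2ccccc2)c(OC)c1OC | intermediate
10 | 2-[2,3-bis(benzyloxy)phenyl]-3-iodo-7,8-dimethoxy-1-methyl-4-oxo-5-(tosyloxy)-4H-chromen-1-ium chloride | COc1cc(OS(=O)(=O)c3ccc(C)cc3)c2C(=O)C(I)=C(c3cccc(OCc4ccccc4)c3OCc3ccccc3)[O+](C)c2c1OC.[Cl-] | intermediate
11 | 2',3'-bis(benzyloxy)-3-iodo-7,8-dimethoxy-5-(tosyloxy)flavone | COc1cc(OS(=O)(=O)c2ccc(C)cc2)c2c(=O)c(I)c(-c3cccc(OCc4ccccc4)c3OCc3ccccc3)oc2c1OC | intermediate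
12 | sodium 2-[2,3-bis(benzyloxy)phenyl]-3,7,8-trimethoxy-4-oxo-4H-chromen-5-olate | COc1cc([O-])c2c(=O)c(OC)c(-c3cccc(OCc4ccccc4)c3OCc3ccccc3)oc2c1OC.[Na+] | intermediate
13 | 2',3'-bis(benzyloxy)-5-hydroxy-3,7,8-trimethoxyflavone | COc1cc(O)c2c(=O)c(OC)c(-c3cccc(OCc4ccccc4)c3OCc3ccccc3)oc2c1OC | intermediate
14 | 5,2',3'-trihydroxy-3,7,8-trimethoxyflavone | COc1cc(O)c2c(=O)c(OC)c(-c3cccc(O)c3O)oc2c1OC | target

## Step count and least certain steps

Total step count: 9 steps. Longest linear sequence: 7 steps (from 1 through steps 1, 2, 5, 6, 7, 8, 9; the sequence from 4 through steps 3, 4, 5, 6, 7, 8, 9 is equally long).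

**Step 7 (key step).** The most likely failure is electrophilic iodination of the electron-rich arenes, or capture of the iodonium ion by the 2'-benzyloxy oxygen in place of closure through the methoxy group. ICl is a strong electrophile and ring B carries two donor groups. The fallback replaces the electrophile-triggered closure by an oxa-Michael closure of a free phenol and brings in iodine afterwards. It sets out from 3 (and from 7, made from 6) and comes back at 11:
- BCl3 in CH2Cl2 at −78 to 0 °C should remove only the methyl group ortho to the aldehyde, through chelation, and give 2-formyl-3-hydroxy-4,5-dimethoxyphenyl 4-methylbenzenesulfonate F1.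
- Two equivalents of 7 (the first is spent on the phenol) should add to give 2-{3-[2,3-bis(benzyloxy)phenyl]-1-hydroxyprop-2-yn-1-yl}-3-hydroxy-4,5-dimethoxyphenyl 4-methylbenzenesulfonate (racemic) F2.
- MnO2 in CH2Cl2 should oxidise the carbinol to 2-{3-[2,3-bis(benzyloxy)phenyl]prop-2-ynoyl}-3-hydroxy-4,5-dimethoxyphenyl 4-methylbenzenesulfonate F3.
- Catalytic TfOH in CH2Cl2 should close the phenol onto the ynone in the 6-endo-dig sense to 2',3'-bis(benzyloxy)-7,8-dimethoxy-5-(tosyloxy)flavone F4.
- I2 with (NH4)2Ce(NO3)6 in MeCN should iodinate C3 and give 11.

**Step 8.** The most likely failures are reductive loss of iodine, ring opening of the pyranone after methoxide attack at C2, and O-methylation of the freed 5-phenoxide by the methyl tosylate formed in the flask. The fallback separates the C–O bond formation from the methylation and the sulfonate cleavage. It sets out from 11 and comes back at 13: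
- Miyaura borylation (B2pin2, PdCl2(dppf), KOAc, dioxane, 80 °C) should give 2',3'-bis(benzyloxy)-7,8-dimethoxy-3-(4,4,5,5-tetramethyl-1,3,2-dioxaborolan-2-yl)-5-(tosyloxy)flavone F5.
- Oxidation with NaBO3·4H2O in THF–H2O should give 2',3'-bis(benzyloxy)-3-hydroxy-7,8-dimethoxy-5-(tosyloxy)flavone F6.
- MeI and K2CO3 in acetone should give 2',3'-bis(benzyloxy)-3,7,8-trimethoxy-5-(tosyloxy)flavone F7.
- K2CO3 in MeOH at reflux should remove the sulfonate and give 13.

**Step 5.** The most likely failure is transfer of the tosyl group from the phenol oxygen to the new alkoxide, which is possible through a six-membered transition state, or attack of the acetylide at sulfur. The fallback avoids any alkoxide by making the ynone through an acyl Sonogashira coupling. It sets out from 3 and 6 and comes back at 9, so that 8 and step 6 are bypassed: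
- Pinnick oxidation (NaClO2, NaH2PO4, 2-methyl-2-butene, t-BuOH–H2O) should give 2,3,4-trimethoxy-6-(tosyloxy)benzoic acid F8.
- (COCl)2 with catalytic DMF in CH2Cl2 should give 2,3,4-trimethoxy-6-(tosyloxy)benzoyl chloride F9.
- Coupling with 6 (PdCl2(PPh3)2, CuI, Et3N, THF, rt) should give 9.

**Step 9.** The most likely failures are incomplete cleavage of the hindered 2'-benzyl ether, slow saturation of the C2=C3 bond on long exposure, and air oxidation of the catechol during isolation. The fallback replaces hydrogenolysis by Lewis-acid debenzylation: BCl3 with pentamethylbenzene as cation scavenger in CH2Cl2 at −78 °C, a temperature at which the methyl ethers should persist. It sets out from 13 and arrives directly at 14; no compound outside the list is made (entry F0).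

## Further compounds

F1 | step 7 | 2-formyl-3-hydroxy-4,5-dimethoxyphenyl 4-methylbenzenesulfonate | COc1cc(OS(=O)(=O)c2ccc(C)cc2)c(C=O)c(O)c1OC
F2 | step 7 | 2-{3-[2,3-bis(benzyloxy)phenyl]-1-hydroxyprop-2-yn-1-yl}-3-hydroxy-4,5-dimethoxyphenyl 4-methylbenzenesulfonate (racemic) | COc1cc(OS(=O)(=O)c2ccc(C)cc2)c(C(O)C#Cc2cccc(OCc3ccccc3)c2OCc2ccccc2)c(O)c1OC
F3 | step 7 | 2-{3-[2,3-bis(benzyloxy)phenyl]prop-2-ynoyl}-3-hydroxy-4,5-dimethoxyphenyl 4-methylbenzenesulfonate | COc1cc(OS(=O)(=O)c2ccc(C)cc2)c(C(=O)C#Cc2cccc(OCc3ccccc3)c2OCc2ccccc2)c(O)c1OC
F4 | step 7 | 2',3'-bis(benzyloxy)-7,8-dimethoxy-5-(tosyloxy)flavone | COc1cc(OS(=O)(=O)c2ccc(C)cc2)c2c(=O)cc(-c3cccc(OCc4ccccc4)c3OCc3ccccc3)oc2c1OC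
F5 | step 8 | 2',3'-bis(benzyloxy)-7,8-dimethoxy-3-(4,4,5,5-tetramethyl-1,3,2-dioxaborolan-2-yl)-5-(tosyloxy)flavone | COc1cc(OS(=O)(=O)c2ccc(C)cc2)c2c(=O)c(B3OC(C)(C)C(C)(C)O3)c(-c3cccc(OCc4ccccc4)c3OCc3ccccc3)oc2c1OC
F6 | step 8 | 2',3'-bis(benzyloxy)-3-hydroxy-7,8-dimethoxy-5-(tosyloxy)flavone | COc1cc(OS(=O)(=O)c2ccc(C)cc2)c2c(=O)c(O)c(-c3cccc(OCc4ccccc4)c3OCc3ccccc3)oc2c1OC
F7 | step 8 | 2',3'-bis(benzyloxy)-3,7,8-trimethoxy-5-(tosyloxy)flavone | COc1cc(OS(=O)(=O)c2ccc(C)cc2)c2c(=O)c(OC)c(-c3cccc(OCc4ccccc4)c3OCc3ccccc3)oc2c1OC
F8 | step 5 | 2,3,4-trimethoxy-6-(tosyloxy)benzoic acid | COc1cc(OS(=O)(=O)c2ccc(C)cc2)c(C(=O)O)c(OC)c1OC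
F9 | step 5 | 2,3,4-trimethoxy-6-(tosyloxy)benzoyl chloride | COc1cc(OS(=O)(=O)c2ccc(C)cc2)c(C(=O)Cl)c(OC)c1OC
F0 | step 9 | none | none
A1 | alternative 1 | 5-(benzyloxy)-3,7,8-trimethoxy-2',3'-bis(trimethylsilyloxy)flavone | COc1cc(OCc2ccccc2)c2c(=O)c(OC)c(-c3cccc(O[Si](C)(C)C)c3O[Si](C)(C)C)oc2c1OC
A2 | alternative 1 | 3-[5-(benzyloxy)-3,7,8-trimethoxy-4-oxo-4H-chromen-2-yl]-2H-pyran-2-one | COc1cc(OCc2ccccc2)c2c(=O)c(OC)c(-c3cccoc3=O)oc2c1OC
A3 | alternative 1 | tris(trimethylsilyloxy)ethene | C[Si](C)(C)OC=C(O[Si](C)(C)C)O[Si](C)(C)C
A4 | alternative 2 | rac-(2R,3S,4S)-5,2',3'-tris(benzyloxy)-7,8-dimethoxyflavan-3,4-diol (2,3-trans-3,4-cis, one enantiomer drawn) | O(Cc1ccccc1)c1cccc([C@@H]2[C@H]([C@@H](O)c3c(OCc4ccccc4)cc(OC)c(OC)c3O2)O)c1OCc1ccccc1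
A5 | alternative 2 | 6-(benzyloxy)-2-{1-[2,3-bis(benzyloxy)phenyl]-2-oxoethoxy}-3,4-dimethoxybenzaldehyde (racemic) | O=CC(Oc1c(OC)c(OC)cc(OCc2ccccc2)c1C=O)c1cccc(OCc2ccccc2)c1OCc1ccccc1
A6 | alternative 2 | 5,2',3'-tris(benzyloxy)-3-hydroxy-7,8-dimethoxyflavone | COc1cc(OCc2ccccc2)c2c(=O)c(O)c(-c3cccc(OCc4ccccc4)c3OCc3ccccc3)oc2c1OC
A7 | alternative 3 | 2',3'-bis(benzyloxy)-5,8-dihydroxy-3,7-dimethoxyflavone | COc1cc(O)c2c(=O)c(OC)c(-c3cccc(OCc4ccccc4)c3OCc3ccccc3)oc2c1O
A8 | alternative 3 | 1-[2,3-bis(benzyloxy)phenyl]-2-methoxy-3-(4-methoxy-3,6-dioxocyclohexa-1,4-dien-1-yl)propane-1,3-dione | COC1=CC(=O)C(C(=O)C(OC)C(=O)c2cccc(OCc3ccccc3)c2OCc2ccccc2)=CC1=O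
A9 | alternative 3 | 1-[2,3-bis(benzyloxy)phenyl]-3-(2,5-dihydroxy-4-methoxyphenyl)-2-methoxypropane-1,3-dione | COc1cc(O)c(C(=O)C(OC)C(=O)c2cccc(OCc3ccccc3)c2OCc2ccccc2)cc1O
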